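## Retrosynthetic overview

1. The strategy rests on the 2,2-dimethyltetrahydrofuran ring (O, C3, C2, C1, C15) that bridges C1 and C3 of the 14-membered carbocycle. Its O–C15 bond (gem-dimethyl C15, 1,4 to the C3 oxygen) is cut last, giving the C3-hydroxy C1-isopropenyl macrocycle 29 (transannular Markovnikov hydroetherification).
2. Macrocycle 29 comes from the macrocyclic enoate 27, closed at C7=C8 by intramolecular Horner–Wadsworth–Emmons olefination of the C7 aldehyde / C8 phosphonoacetate 26.
3. 26 comes from an Evans syn-aldol (C3–C4 bond, sets C3 and C4) between aldehyde 15 and imide 21.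
4. 15 comes from (R)-limonene 1,2-oxide: ring cleavage supplies C1 with its isopropenyl group; the methyl ketone is taken to an alkyne, extended with ethylene oxide, and iron-catalysed syn-carbomagnesiation sets (Z)-C11=C12; the derived iodide alkylates triethyl phosphonoacetate (C8–C9).
5. Ring order: carbocycle first (step 15), tetrahydrofuran second (step 18); the finish is desilylation, allylic oxidation to the C19 enal and malonylation of the C18 hydroxyl.

Key step: step 18

Remark: cembrane numbering of the target (ring C1–C14, ether carbon C15, C18 on C4, C19 on C8, C20 on C12) is used for all intermediates; the phosphonate-bearing carbon C8 in 14, 15 and 23–26 is an epimer mixture that is erased in step 15.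

Assumption: commercial (+)-limonene 1,2-oxide (the cis/trans epoxide mixture derived from (R)-limonene) is taken as the chiral-pool starting material; both diastereomers converge in step 1.

## Route

Step 1
Reactants: 1 (4R)-limonene 1,2-oxide (cis/trans mixture)
Product: 3 (3R)-6-oxo-3-(prop-1-en-2-yl)heptanal, via limonene-1,2-diol 2 (not isolated)
Conditions: H5IO6, THF/H2O, 0 °C → rt
Reagents that add atoms: water, O
Why: Acid-promoted hydrolysis of the epoxide to the trans-diol and Malaprade glycol cleavage open the ring between the two oxygenated carbons, so both epoxide diastereomers converge on one keto aldehyde in which the isopropenyl-bearing stereocentre (later C1) is untouched.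

Step 2
Reactants: 3 (3R)-6-oxo-3-(prop-1-en-2-yl)heptanal
Product: 4 (5R)-7,7-dimethoxy-5-(prop-1-en-2-yl)heptan-2-one
Conditions: HC(OMe)3, CeCl3·7H2O (cat.), MeOH, 0 °C → rt
Reagents that add atoms: trimethyl orthoformate, COC(OC)OC; methanol, CO
Why: Lewis-acid-catalysed acetalisation with trimethyl orthoformate converts the aldehyde far faster than the methyl ketone (chemoselective acetal formation), which frees the ketone for the alkyne synthesis.

Step 3
Reactants: 4 (5R)-7,7-dimethoxy-5-(prop-1-en-2-yl)heptan-2-one
Product: 6 (5R)-7,7-dimethoxy-5-(prop-1-en-2-yl)hept-1-yne, via enol diethyl phosphate 5 (not isolated)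
Conditions: LiN(i-Pr)2, THF, −78 °C; ClP(O)(OEt)2, −78 °C → rt; LiN(i-Pr)2 (2.3 equiv), −78 °C → rt; aq. NH4Cl
Reagents that add atoms: none
Why: Kinetic deprotonation at the methyl group, O-phosphorylation and base-induced elimination of the resulting terminal enol phosphate convert the methyl ketone into the terminal alkyne (enol phosphate elimination), so that the former ketone carbon becomes C12 and the former methyl carbon C11, with the stereocentre remote from all anionic sites.

Step 4
Reactants: 6 (5R)-7,7-dimethoxy-5-(prop-1-en-2-yl)hept-1-yne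
Product: 8 (7R)-9,9-dimethoxy-7-(prop-1-en-2-yl)non-3-yn-1-ol, via lithium acetylide 7 (not isolated)
Conditions: n-BuLi, THF, −78 °C; ethylene oxide, DMPU, −78 °C → rt; aq. NH4Cl
Reagents that add atoms: ethylene oxide, C1CO1
Why: The lithium acetylide opens ethylene oxide by SN2 attack in the presence of a dipolar aprotic cosolvent, which avoids a Lewis acid that could ionise the dimethyl acetal and adds C10 and C9 with the hydroxyl needed to direct the next step.

Step 5
Reactants: 8 (7R)-9,9-dimethoxy-7-(prop-1-en-2-yl)non-3-yn-1-ol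
Product: 10 (3Z,7R)-9,9-dimethoxy-4-methyl-7-(prop-1-en-2-yl)non-3-en-1-ol, via alkenylmagnesium bromide 9 (not isolated)
Conditions: MeMgBr (5 equiv), Fe(acac)3 (15 mol %), THF, −78 → 0 °C; aq. NH4Cl
Reagents that add atoms: methylmagnesium bromide, C[Mg]Br
Why: Iron-catalysed alkoxide-directed carbomagnesiation of the homopropargylic alcohol delivers methyl to the distal alkyne carbon and magnesium to the proximal one in a syn addition held by a five-membered magnesium alkoxide chelate, so protonation should give the trisubstituted (Z)-alkene C11=C12 with C13 and C10 cis.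

Step 6
Reactants: 10 (3Z,7R)-9,9-dimethoxy-4-methyl-7-(prop-1-en-2-yl)non-3-en-1-ol
Product: 11 (3Z,7R)-1-iodo-9,9-dimethoxy-4-methyl-7-(prop-1-en-2-yl)non-3-ene
Conditions: I2, PPh3, imidazole, CH2Cl2, 0 °C → rt
Reagents that add atoms: iodine, II
Why: Appel-type iodination (PPh3, I2, imidazole) replaces the primary hydroxyl by iodide through SN2 displacement of an alkoxyphosphonium ion under buffered conditions that leave the acetal and both alkenes untouched.

Step 7
Reactants: 11 (3Z,7R)-1-iodo-9,9-dimethoxy-4-methyl-7-(prop-1-en-2-yl)non-3-ene; 12 triethyl phosphonoacetate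
Product: 14 ethyl (5Z,9R)-2-(diethoxyphosphoryl)-11,11-dimethoxy-6-methyl-9-(prop-1-en-2-yl)undec-5-enoate, via sodium phosphonoacetate enolate 13 (not isolated)
Conditions: NaH (2.3 equiv), 12 (2.5 equiv), THF, 0 °C → rt; then 11, DMSO, 50 °C
Reagents that add atoms: none
Why: The soft sodium enolate of triethyl phosphonoacetate, used in excess to suppress dialkylation, should displace the unhindered primary iodide by SN2 C-alkylation to form the C8–C9 bond, and the new phosphonate-bearing carbon is an inconsequential epimer mixture that is erased in step 15.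

Step 8
Reactants: 14 ethyl (5Z,9R)-2-(diethoxyphosphoryl)-11,11-dimethoxy-6-methyl-9-(prop-1-en-2-yl)undec-5-enoate
Product: 15 ethyl (5Z,9R)-2-(diethoxyphosphoryl)-6-methyl-11-oxo-9-(prop-1-en-2-yl)undec-5-enoate
Conditions: p-TsOH·H2O (cat.), acetone/H2O, rt
Reagents that add atoms: water, O
Why: Acyclic dimethyl acetals hydrolyse under catalytic sulfonic acid in wet acetone at room temperature (acetal hydrolysis), conditions that the phosphonate, the ester and the two alkenes should tolerate.

Step 9
Reactants: 16 2-(3-chloropropyl)-1,3-dioxolane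
Product: 18 4-(1,3-dioxolan-2-yl)butanoic acid, via Grignard reagent 17 (not isolated)
Conditions: Mg, I2 (cat.), THF, 50 °C; CO2, −20 °C → rt; cold dilute HCl to pH 4
Reagents that add atoms: carbon dioxide, O=C=O
Why: Magnesium insertion into the primary chloride and carboxylation of the Grignard reagent with CO2 give the acid, the cyclic acetal being stable to the organomagnesium and to a brief cold acidification.

Step 10
Reactants: 18 4-(1,3-dioxolan-2-yl)butanoic acid; 19 (S)-4-benzyl-2-oxazolidinone
Product: 21 (S)-4-benzyl-3-[4-(1,3-dioxolan-2-yl)butanoyl]oxazolidin-2-one, via mixed pivalic anhydride 20 (not isolated)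
Conditions: t-BuCOCl, Et3N, THF, −20 °C; then 19, LiCl, −20 °C → rt
Reagents that add atoms: none
Why: Activation of the acid as the mixed pivalic anhydride and N-acylation of the oxazolidinone in the presence of LiCl and Et3N is the standard imide synthesis, and the steric bulk of the pivaloyl group directs attack to the desired carbonyl.

Step 11
Reactants: 21 (S)-4-benzyl-3-[4-(1,3-dioxolan-2-yl)butanoyl]oxazolidin-2-one; 15 ethyl (5Z,9R)-2-(diethoxyphosphoryl)-6-methyl-11-oxo-9-(prop-1-en-2-yl)undec-5-enoate
Product: 23 (S)-4-benzyl-3-[(2S,3R,5R,8Z)-12-(diethoxyphosphoryl)-2-[2-(1,3-dioxolan-2-yl)ethyl]-13-ethoxy-3-hydroxy-8-methyl-13-oxo-5-(prop-1-en-2-yl)tridec-8-enoyl]oxazolidin-2-one, via dibutylboron enolate 22 (not isolated)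
Conditions: Bu2BOTf, i-Pr2NEt, CH2Cl2, −78 → 0 °C; then 15, −78 → 0 °C; pH 7 buffer, MeOH, H2O2, 0 °C
Reagents that add atoms: none
Why: Evans syn-aldol reaction: the (Z)-dibutylboron enolate reacts through a chair Zimmerman–Traxler transition state on the face opposite the benzyl group of the (S)-auxiliary, which forms the C3–C4 bond and sets C4 (S in the imide, R after reduction) and C3 (R) syn to each other under reagent control that the remote C1 centre should not override.

Step 12
Reactants: 23 syn-aldol adduct
Product: 24 ethyl (5Z,9R,11R,12R)-2-(diethoxyphosphoryl)-14-(1,3-dioxolan-2-yl)-11-hydroxy-12-(hydroxymethyl)-6-methyl-9-(prop-1-en-2-yl)tetradec-5-enoate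
Conditions: NaBH4, THF/H2O (4:1), 0 °C → rt
Reagents that add atoms: none
Why: NaBH4 in wet THF reduces the activated N-acyl oxazolidinone to the primary alcohol (reductive auxiliary removal) much faster than the ethyl ester of the phosphonoacetate, so C18 reaches the alcohol level without touching C3 or C4.

Step 13
Reactants: 24 C3,C18-diol
Product: 25 ethyl (5Z,9R,11R,12R)-11-acetoxy-12-(acetoxymethyl)-2-(diethoxyphosphoryl)-14-(1,3-dioxolan-2-yl)-6-methyl-9-(prop-1-en-2-yl)tetradec-5-enoate
Conditions: Ac2O, pyridine, DMAP (cat.), CH2Cl2, 0 °C → rt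
Reagents that add atoms: acetic anhydride, CC(=O)OC(C)=O
Why: DMAP-catalysed acetylation caps both hydroxyls, the C3 acetate preventing lactol formation with the C7 aldehyde and oxa-Michael addition after ring closure, and both acetates being removed later by the hydride that reduces the ester.

Step 14
Reactants: 25 diacetate dioxolane
Product: 26 ethyl (5Z,9R,11R,12R)-11-acetoxy-12-(acetoxymethyl)-2-(diethoxyphosphoryl)-6-methyl-15-oxo-9-(prop-1-en-2-yl)pentadec-5-enoate
Conditions: p-TsOH·H2O (cat.), acetone/H2O (10:1), 40 °C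
Reagents that add atoms: water, O
Why: Acid-catalysed hydrolysis of the 1,3-dioxolane in wet acetone (transacetalisation) unmasks the C7 aldehyde, while acetates, phosphonate and the unactivated alkenes should survive catalytic sulfonic acid at mild temperature.

Step 15
Reactants: 26 C7 aldehyde / C8 phosphonoacetate
Product: 27 ethyl (1R,3R,4R,7E,11Z)-3,18-diacetoxycembra-7,11,15(17)-trien-19-oate (14-membered ring)
Conditions: LiCl, DBU, MeCN, 0.002 M (slow addition of 26), rt
Reagents that add atoms: none
Why: Intramolecular Horner–Wadsworth–Emmons olefination under Masamune–Roush conditions (LiCl, amidine base) at high dilution closes the 14-membered ring at C7=C8, the α-alkyl phosphonoacetate giving the (E)-2-alkyl enoate (ester trans to C6) through the more stable oxaphosphetane, and the mild base sparing the acetates.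

Step 16
Reactants: 27 macrocyclic enoate diacetate
Product: 28 (1R,3R,4R,7E,11Z)-cembra-7,11,15(17)-triene-3,18,19-triol
Conditions: i-Bu2AlH (8 equiv), CH2Cl2, −78 → 0 °C; aq. potassium sodium tartrate
Reagents that add atoms: none
Why: Excess i-Bu2AlH reduces the conjugated ester in a 1,2 sense to the allylic alcohol and cleaves both acetates reductively in the same operation, a hydride reduction that leaves the three alkenes and all stereocentres untouched.

Step 17
Reactants: 28 macrocyclic triol
Product: 29 (1R,3R,4R,7E,11Z)-18,19-bis(tert-butyldiphenylsilyloxy)cembra-7,11,15(17)-trien-3-ol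
Conditions: t-BuPh2SiCl (2.2 equiv), imidazole, CH2Cl2, 0 °C
Reagents that add atoms: tert-butyl(chloro)diphenylsilane, CC(C)(C)[Si](Cl)(c1ccccc1)c1ccccc1
Why: The bulky chlorosilane silylates the two primary hydroxyls at C18 and C19 much faster than the secondary C3 hydroxyl, which is flanked by the C4 branch, so the nucleophile of the key step stays free (selective silylation).

Step 18
Reactants: 29 C3-hydroxy C1-isopropenyl macrocycle
Product: 30 (1R,3R,4R,7E,11Z)-18,19-bis(tert-butyldiphenylsilyloxy)-3,15-epoxycembra-7,11-diene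
Conditions: Co(salen) complex [N,N′-bis(3,5-di-tert-butylsalicylidene)-2,3-dimethylbutane-2,3-diaminatocobalt, divalent cobalt] (5 mol %), N-fluoro-2,4,6-trimethylpyridinium tetrafluoroborate, PhSiH3, PhCF3 (0.02 M), 0 °C → rt
Reagents that add atoms: none
Why: The cobalt(salen) catalyst is oxidised by the N-fluoropyridinium salt and converted by PhSiH3 into a cobalt hydride of trivalent cobalt that transfers a hydrogen atom to the terminal carbon C16 of the isopropenyl group, and the tertiary C15 radical is captured by cobalt and oxidised to an electrophilic alkylcobalt species of tetravalent cobalt that the C3 hydroxyl displaces to form the O–C15 bond. The closest known reaction is the cobalt-catalysed hydrogen-atom-transfer Markovnikov hydroalkoxylation of 4-methylpent-4-en-1-ols to 2,2-dimethyltetrahydrofurans (Mukaiyama-type radical-polar crossover), applied here to an alkenol embedded in a macrocycle. The tetrahydrofuran (O, C3, C2, C1, C15) closes in the 5-exo mode and becomes the bridge across the 14-membered ring. No stereocentre is created because C15 carries two methyl groups, and the cis arrangement of C4 and C14 on the new ring follows from the C1 and C3 configurations set in steps 1 and 11. The step needs chemoselective hydrogen-atom transfer to the exocyclic 1,1-disubstituted alkene over the trisubstituted C7=C8 and C11=C12 alkenes, which the steric demand of the cobalt hydride secures, and Markovnikov regioselectivity, which the tertiary radical secures. The 1,4 relationship of the free C3 hydroxyl to C15 makes ether formation faster than participation of the silyl ethers or transannular attack by C11=C12.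

Step 19
Reactants: 30 bridged bis-silyl ether
Product: 31 (1R,3R,4R,7E,11Z)-3,15-epoxycembra-7,11-diene-18,19-diol
Conditions: Bu4NF, THF, 0 °C → rt; aq. NH4Cl
Reagents that add atoms: none
Why: Fluoride cleaves both primary silyl ethers (desilylation) before the enal is formed, so the base-sensitive hydroxy enal is never exposed to fluoride, and the ether bridge and alkenes are inert.

Step 20
Reactants: 31 bridged diol
Product: 32 (1R,3R,4R,7E,11Z)-3,15-epoxy-18-hydroxycembra-7,11-dien-19-al
Conditions: MnO2 (activated, excess), CH2Cl2, rt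
Reagents that add atoms: none
Why: Activated MnO2 oxidises only the allylic C19 alcohol to the conjugated aldehyde (chemoselective allylic oxidation) under neutral conditions, leaving the saturated C18 alcohol and the (E)-geometry of C7=C8 unchanged.

Step 21
Reactants: 32 hydroxy enal
Product: 33 (1R,3R,4R,7E,11Z)-3,15-epoxy-19-oxocembra-7,11-dien-18-yl hydrogen malonate (CNP0170412.1)
Conditions: Meldrum's acid (1.2 equiv), toluene, 80 °C
Reagents that add atoms: Meldrum's acid (2,2-dimethyl-1,3-dioxane-4,6-dione), CC1(C)OC(=O)CC(=O)O1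
Why: The primary C18 alcohol opens Meldrum's acid on heating with loss of acetone (acylation by an activated cyclic malonate), which gives the malonic half ester directly and without base, conditions under which condensation at the hindered α-branched enal should be slow.

## Compound list

1 | (4R)-limonene 1,2-oxide, cis/trans mixture at the epoxide | CC12OC1C[C@@H](CC2)C(C)=C | starting material
2 | (4R)-p-menth-8-ene-1,2-diol (limonene-1,2-diol, trans-diol) | CC1(O)C(O)C[C@@H](CC1)C(C)=C | intermediate (not isolated)
3 | (3R)-6-oxo-3-(prop-1-en-2-yl)heptanal | O=CC[C@@H](CCC(C)=O)C(C)=C | intermediate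
4 | (5R)-7,7-dimethoxy-5-(prop-1-en-2-yl)heptan-2-one | COC(OC)C[C@@H](CCC(C)=O)C(C)=C | intermediate
5 | diethyl (5R)-7,7-dimethoxy-5-(prop-1-en-2-yl)hept-1-en-2-yl phosphate | COC(OC)C[C@@H](CCC(=C)OP(=O)(OCC)OCC)C(C)=C | intermediate (not isolated)
6 | (5R)-7,7-dimethoxy-5-(prop-1-en-2-yl)hept-1-yne | COC(OC)C[C@@H](CCC#C)C(C)=C | intermediate
7 | lithium acetylide of 6 | COC(OC)C[C@@H](CCC#C[Li])C(C)=C | intermediate (not isolated)
8 | (7R)-9,9-dimethoxy-7-(prop-1-en-2-yl)non-3-yn-1-ol | COC(OC)C[C@@H](CCC#CCCO)C(C)=C | intermediate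
9 | alkenylmagnesium bromide, bromomagnesium alkoxide (Mg on C11 cis to the new methyl) | COC(OC)C[C@@H](CC/C(C)=C(/[Mg]Br)CCO[Mg]Br)C(C)=C | intermediate (not isolated)
10 | (3Z,7R)-9,9-dimethoxy-4-methyl-7-(prop-1-en-2-yl)non-3-en-1-ol | COC(OC)C[C@@H](CC/C(C)=C\CCO)C(C)=C | intermediate
11 | (3Z,7R)-1-iodo-9,9-dimethoxy-4-methyl-7-(prop-1-en-2-yl)non-3-ene | COC(OC)C[C@@H](CC/C(C)=C\CCI)C(C)=C | intermediate
12 | triethyl phosphonoacetate | CCOC(=O)CP(=O)(OCC)OCC | starting material
13 | sodium enolate of triethyl phosphonoacetate | CCOC(=O)[CH-]P(=O)(OCC)OCC.[Na+] | intermediate (not isolated)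
14 | ethyl (5Z,9R)-2-(diethoxyphosphoryl)-11,11-dimethoxy-6-methyl-9-(prop-1-en-2-yl)undec-5-enoate (epimers at C8) | COC(OC)C[C@@H](CC/C(C)=C\CCC(C(=O)OCC)P(=O)(OCC)OCC)C(C)=C | intermediate
15 | ethyl (5Z,9R)-2-(diethoxyphosphoryl)-6-methyl-11-oxo-9-(prop-1-en-2-yl)undec-5-enoate (epimers at C8) | O=CC[C@@H](CC/C(C)=C\CCC(C(=O)OCC)P(=O)(OCC)OCC)C(C)=C | intermediate
16 | 2-(3-chloropropyl)-1,3-dioxolane | ClCCCC1OCCO1 | starting material
17 | [3-(1,3-dioxolan-2-yl)propyl]magnesium chloride | Cl[Mg]CCCC1OCCO1 | intermediate (not isolated)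
18 | 4-(1,3-dioxolan-2-yl)butanoic acid | OC(=O)CCCC1OCCO1 | intermediate
19 | (S)-4-benzyl-2-oxazolidinone | O=C1N[C@@H](Cc2ccccc2)CO1 | starting material
20 | 4-(1,3-dioxolan-2-yl)butanoic pivalic anhydride | CC(C)(C)C(=O)OC(=O)CCCC1OCCO1 | intermediate (not isolated)
21 | (S)-4-benzyl-3-[4-(1,3-dioxolan-2-yl)butanoyl]oxazolidin-2-one | O=C(CCCC1OCCO1)N1[C@@H](Cc2ccccc2)COC1=O | intermediate
22 | (Z)-dibutylboron enolate of 21 | CCCCB(CCCC)O/C(=C\CCC1OCCO1)N1[C@@H](Cc2ccccc2)COC1=O | intermediate (not isolated)
23 | syn-aldol adduct: imide of the (S)-auxiliary with C4 (S), C3 (R)-OH, C1 (R), (Z)-C11=C12, C7 dioxolane, C8 phosphonoacetate (epimers at C8) | O1CCOC1CC[C@H](C(=O)N2[C@@H](Cc3ccccc3)COC2=O)[C@H](O)C[C@@H](CC/C(C)=C\CCC(C(=O)OCC)P(=O)(OCC)OCC)C(C)=C | intermediate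
24 | C3,C18-diol: ethyl (5Z,9R,11R,12R)-2-(diethoxyphosphoryl)-14-(1,3-dioxolan-2-yl)-11-hydroxy-12-(hydroxymethyl)-6-methyl-9-(prop-1-en-2-yl)tetradec-5-enoate | O1CCOC1CC[C@H](CO)[C@H](O)C[C@@H](CC/C(C)=C\CCC(C(=O)OCC)P(=O)(OCC)OCC)C(C)=C | intermediate
25 | C3,C18-diacetate of 24 | O1CCOC1CC[C@H](COC(C)=O)[C@H](OC(C)=O)C[C@@H](CC/C(C)=C\CCC(C(=O)OCC)P(=O)(OCC)OCC)C(C)=C | intermediate
26 | C7 aldehyde: ethyl (5Z,9R,11R,12R)-11-acetoxy-12-(acetoxymethyl)-2-(diethoxyphosphoryl)-6-methyl-15-oxo-9-(prop-1-en-2-yl)pentadec-5-enoate | O=CCC[C@H](COC(C)=O)[C@H](OC(C)=O)C[C@@H](CC/C(C)=C\CCC(C(=O)OCC)P(=O)(OCC)OCC)C(C)=C | intermediate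
27 | ethyl (1R,3R,4R,7E,11Z)-3,18-diacetoxycembra-7,11,15(17)-trien-19-oate (14-membered ring; C1 isopropenyl, C12 methyl) | C/C1=C/CC/C(C(=O)OCC)=C\CC[C@H](COC(C)=O)[C@H](OC(C)=O)C[C@@H](CC1)C(C)=C | intermediate
28 | (1R,3R,4R,7E,11Z)-cembra-7,11,15(17)-triene-3,18,19-triol | C/C1=C/CC/C(CO)=C\CC[C@H](CO)[C@H](O)C[C@@H](CC1)C(C)=C | intermediate
29 | (1R,3R,4R,7E,11Z)-18,19-bis(tert-butyldiphenylsilyloxy)cembra-7,11,15(17)-trien-3-ol (key-step precursor) | C/C1=C/CC/C(CO[Si](c2ccccc2)(c3ccccc3)C(C)(C)C)=C\CC[C@H](CO[Si](c4ccccc4)(c5ccccc5)C(C)(C)C)[C@H](O)C[C@@H](CC1)C(C)=C | intermediate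
30 | (1R,3R,4R,7E,11Z)-18,19-bis(tert-butyldiphenylsilyloxy)-3,15-epoxycembra-7,11-diene (key-step product) | C/C1=C/CC/C(CO[Si](c3ccccc3)(c4ccccc4)C(C)(C)C)=C\CC[C@H](CO[Si](c5ccccc5)(c6ccccc6)C(C)(C)C)[C@H]2C[C@@H](CC1)C(C)(C)O2 | intermediate
31 | (1R,3R,4R,7E,11Z)-3,15-epoxycembra-7,11-diene-18,19-diol | C/C1=C/CC/C(CO)=C\CC[C@H](CO)[C@H]2C[C@@H](CC1)C(C)(C)O2 | intermediate
32 | (1R,3R,4R,7E,11Z)-3,15-epoxy-18-hydroxycembra-7,11-dien-19-al | C/C1=C/CC/C(C=O)=C\CC[C@H](CO)[C@H]2C[C@@H](CC1)C(C)(C)O2 | intermediate
33 | (1R,3R,4R,7E,11Z)-3,15-epoxy-19-oxocembra-7,11-dien-18-yl hydrogen malonate (CNP0170412.1) | C/C1=C/CC/C(C=O)=C\CC[C@H](COC(=O)CC(=O)O)[C@H]2C[C@@H](CC1)C(C)(C)O2 | target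

## Step count and risks

Total step count: 21. Longest linear sequence: 19 steps (steps 1–8 and 11–21, from 1); the imide branch adds steps 9 and 10.

Steps most likely to fail:

1. Step 18 (key step). Hydrogen-atom transfer may not be followed by capture, giving net reduction of the isopropenyl group or its isomerisation to the isopropylidene; the C15 radical or cation may be trapped across the ring by C11=C12; or turnover may be slow at the hindered macrocyclic alkene. Fallback (alkoxymercuration–demercuration instead of hydrogen-atom transfer): setting out from 29, Hg(OCOCF3)2 (divalent mercury) in THF at −20 °C should add to the isopropenyl group with capture by the C3 hydroxyl to give the alkylmercury trifluoroacetate F1, which alkaline NaBH4 at 0 °C reduces to 30, where the route is rejoined.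

2. Step 15. Intermolecular olefination (oligomers) may outrun ring closure, or E selectivity may be lost in the constrained ring-forming elimination. Fallback (ring-closing metathesis instead of olefination): setting out from 25, K2CO3 and paraformaldehyde in THF at 60 °C convert the phosphonoacetate into the 2-substituted acrylate F2; acid hydrolysis of the dioxolane (p-TsOH·H2O, wet acetone) gives the aldehyde F3; Wittig methylenation (Ph3P=CH2, THF, −78 °C) gives the terminal alkene F4; and second-generation Grubbs catalyst RuCl2(=CHPh)(PCy3)(H2IMes) in dilute toluene at 80 °C closes C7=C8 with loss of ethylene to return to 27, the (E)-enoate being the thermodynamic product.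

3. Step 21. Meldrum's acid may condense at the aldehyde (Knoevenagel), or the C18 hydroxyl may add in a conjugate sense to C7 of the enal under the acidic, heated conditions. Fallback (two-stage acylation at or below room temperature): setting out from 32, coupling with allyl hydrogen malonate (EDC·HCl, DMAP cat., CH2Cl2, 0 °C) gives the allyl malonate F5; Pd(PPh3)4 (zerovalent palladium, cat.) with potassium 2-ethylhexanoate in EtOAc/CH2Cl2 at rt transfers the allyl group to the carboxylate scavenger, and acidification to pH 3 then gives 33.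

## Further compounds

F1 | step 18 | C16-mercurated ether: (1R,3R,4R,7E,11Z)-18,19-bis(tert-butyldiphenylsilyloxy)-3,15-epoxycembra-7,11-dien-16-ylmercury trifluoroacetate (epimers at C15) | C/C1=C/CC/C(CO[Si](c3ccccc3)(c4ccccc4)C(C)(C)C)=C\CC[C@H](CO[Si](c5ccccc5)(c6ccccc6)C(C)(C)C)[C@H]2C[C@@H](CC1)C(C)(C[Hg]OC(=O)C(F)(F)F)O2
F2 | step 15 | 2-substituted acrylate with C7 dioxolane (C8 methylene ester, C3/C18 diacetate) | O1CCOC1CC[C@H](COC(C)=O)[C@H](OC(C)=O)C[C@@H](CC/C(C)=C\CCC(=C)C(=O)OCC)C(C)=C
F3 | step 15 | 2-substituted acrylate with C7 aldehyde | O=CCC[C@H](COC(C)=O)[C@H](OC(C)=O)C[C@@H](CC/C(C)=C\CCC(=C)C(=O)OCC)C(C)=C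
F4 | step 15 | metathesis substrate with C7 terminal alkene and C8 methylene ester | C=CCC[C@H](COC(C)=O)[C@H](OC(C)=O)C[C@@H](CC/C(C)=C\CCC(=C)C(=O)OCC)C(C)=C
F5 | step 21 | allyl (1R,3R,4R,7E,11Z)-3,15-epoxy-19-oxocembra-7,11-dien-18-yl malonate | C/C1=C/CC/C(C=O)=C\CC[C@H](COC(=O)CC(=O)OCC=C)[C@H]2C[C@@H](CC1)C(C)(C)O2
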